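**Plan**

- Feature: number the central ring C1 (OMe), C2 (CH2Ar), C3 (OH), C4 (CH2Ar), C5 (CH2CH2Ar'), C6 (CH2Ar). C1–C4 carry the O,C,O,C pattern of a doubly enolised 2,4-dibenzylcyclohexane-1,3-dione, and C5–C6 carry two carbon chains like a disubstituted alkyne. This is the pattern an Alder–Rickert benzannulation delivers.
- Retrosynthetic cuts, in order: the four O–CH2Ph bonds and the O–Si bond; the C6 benzylic CH2 back to an aryl ketone; then ring bonds C4–C5 and C1–C6, with a C2H4 bridge restored between C1 and C4.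
- The cyclohexadiene is cut further at O–Si, the C4–benzyl bond, O–CH3 and the C2–benzyl bond, back to cyclohexane-1,3-dione. The ynone is cut at the C(O)–C(sp) bond and at the propargylic C–C bond.
- Forward: the purchased dione ring is benzylated at C2, O-methylated, benzylated at C4 and silyl-enolised (steps 1–4). The ynone is made in two steps (5–6). The central benzene ring, the only ring formed, arises in step 7. Ketone deoxygenation, desilylation and debenzylation follow (8–11).
- Stereochemistry: the target has no stereogenic element. The stereocentres that appear in 8, 18 and 20 are racemic and are erased in steps 4, 7 and 9.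

Key step: step 7

Assumption: the target is achiral (no stereocentre, no configurationally stable axis), so "single enantiomer" is read as the single constitution shown and no asymmetric step is needed.

**Route**

Step 1
Reactants: 1 cyclohexane-1,3-dione; 2 4-(benzyloxy)benzaldehyde
Product: 4 2-[4-(benzyloxy)benzyl]cyclohexane-1,3-dione, via 2-[4-(benzyloxy)benzylidene]cyclohexane-1,3-dione 3 (not isolated)
Conditions: Hantzsch ester (1.0 equiv), L-proline (10 mol %), CH2Cl2, rt
Reagents that add atoms: none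
Why: Three-component reductive Knoevenagel alkylation: the amine-catalysed condensation gives benzylidene dione 3, which the Hantzsch ester reduces at once by conjugate hydride transfer, so a second dione cannot add and only the C2-monobenzyl dione should form.

Step 2
Reactants: 4 2-[4-(benzyloxy)benzyl]cyclohexane-1,3-dione
Product: 5 2-[4-(benzyloxy)benzyl]-3-methoxycyclohex-2-en-1-one
Conditions: HC(OMe)3, p-TsOH·H2O (cat.), MeOH, rt → 50 °C
Reagents that add atoms: trimethyl orthoformate, COC(OC)OC (methoxy donor, in exchange with the solvent methanol, CO)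
Why: Acid-catalysed enol etherification of a cyclic 1,3-dione driven by orthoformate dehydration; the two carbonyls are equivalent, so a single vinylogous ester is expected and the benzyl ether is inert.

Step 3
Reactants: 5 2-[4-(benzyloxy)benzyl]-3-methoxycyclohex-2-en-1-one; 6 1-(benzyloxy)-4-(bromomethyl)benzene
Product: 8 rac-2,6-bis[4-(benzyloxy)benzyl]-3-methoxycyclohex-2-en-1-one, via lithium cross-conjugated enolate 7 (not isolated)
Conditions: LDA (commercial solution, 1.1 equiv), THF, −78 °C; then 6, −78 → 0 °C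
Reagents that add atoms: none
Why: Stork–Danheiser-type kinetic α′-deprotonation of the vinylogous ester gives enolate 7, which the reactive benzylic bromide C-alkylates; the new C6 stereocentre forms racemic and is planarised in step 4.

Step 4
Reactants: 8 rac-2,6-bis[4-(benzyloxy)benzyl]-3-methoxycyclohex-2-en-1-one
Product: 10 1,3-bis[4-(benzyloxy)benzyl]-2-[(tert-butyldimethylsilyl)oxy]-4-methoxycyclohexa-1,3-diene, via lithium dienolate 9 (not isolated)
Conditions: LDA (commercial solution, 1.2 equiv), THF, −78 °C; then TBSOTf, −78 → 0 °C; Et3N, pentane, cold aq NaHCO3 wash; used crude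
Reagents that add atoms: tert-butyldimethylsilyl trifluoromethanesulfonate, CC(C)(C)[Si](C)(C)OS(=O)(=O)C(F)(F)F
Why: Silyl enol ether formation under kinetic control: the tertiary α′-C–H remains the kinetically preferred site over the γ-CH2 (as in geminal α′-dialkylation of vinylogous esters), and the reactive silyl triflate O-silylates the hindered enolate to fix the cross-conjugated 1-methoxy-3-silyloxy diene.

Step 5
Reactants: 11 1-(benzyloxy)-3-(bromomethyl)benzene; 12 trimethyl(prop-1-yn-1-yl)silane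
Product: 15 1-(benzyloxy)-3-(but-3-yn-1-yl)benzene, via 3-lithio-1-(trimethylsilyl)propyne 13 (not isolated), via silyl-capped butynylarene 14 (not isolated)
Conditions: 12, n-BuLi, THF, −78 °C; then 11, −78 → 0 °C; then MeOH, K2CO3, rt
Reagents that add atoms: none
Why: Propargylic lithiation of the silylpropyne and SN2 alkylation by the benzylic bromide occur at the CH2 terminus because silicon blocks the alkyne end, and base-catalysed methanolysis then cleaves the C(sp)–Si bond in the same flask.

Step 6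
Reactants: 15 1-(benzyloxy)-3-(but-3-yn-1-yl)benzene; 16 4-(benzyloxy)benzoyl chloride
Product: 17 1-[4-(benzyloxy)phenyl]-5-[3-(benzyloxy)phenyl]pent-2-yn-1-one
Conditions: PdCl2(PPh3)2 (2 mol %), CuI (4 mol %), Et3N, THF, rt
Reagents that add atoms: none
Why: Acyl Sonogashira coupling of a terminal alkyne with an aroyl chloride gives the conjugated ynone under mild conditions that spare the benzyl ethers.

Step 7
Reactants: 10 1,3-bis[4-(benzyloxy)benzyl]-2-[(tert-butyldimethylsilyl)oxy]-4-methoxycyclohexa-1,3-diene; 17 1-[4-(benzyloxy)phenyl]-5-[3-(benzyloxy)phenyl]pent-2-yn-1-one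
Product: 19 [4-(benzyloxy)phenyl]{3,5-bis[4-(benzyloxy)benzyl]-6-{2-[3-(benzyloxy)phenyl]ethyl}-4-[(tert-butyldimethylsilyl)oxy]-2-methoxyphenyl}methanone, via bicyclo[2.2.2]octa-2,5-diene cycloadduct 18 (not isolated)
Conditions: 10 (1.5 equiv), mesitylene (ca. 1 M), 165 °C, Ar, base-washed sealed tube
Reagents that add atoms: none
Why: Alder–Rickert reaction: the ring-locked cisoid diene of 10 undergoes a normal-demand, asynchronous [4+2] cycloaddition with the aroyl-activated alkyne of 17 to give bicyclo[2.2.2]octa-2,5-diene 18 (bridgeheads C1–OMe and C4–CH2Ar), which at the same temperature loses its C7–C8 bridge as ethylene by retro-[4+2], the gain of aromaticity making this irreversible. The closest known reaction type is the Diels–Alder/retro-Diels–Alder benzannulation of 1-alkoxy-3-silyloxycyclohexa-1,3-dienes with alkynyl ketones and esters. The one new ring, the six-membered central benzene, is closed by intermolecular [4+2] formation of C4–C5 and C1–C6, first as the cyclohexadiene half of the bicycle and then as the arene after extrusion. No stereocentre survives, since the two bridgehead centres of 18 are racemic and vanish on aromatisation. The step needs regioselectivity, and the substrate supplies it electronically: both oxygen donors (C3–OSi directly, C1–OMe vinylogously) raise the HOMO coefficient at diene terminus C4, which bonds to the electrophilic β-carbon of the ynone (bearing the arylethyl chain), so the aroyl-bearing α-carbon closes onto C1 and the ketone ends at C6 next to OMe. Excess diene, high concentration and acid-free glassware are chosen because both new bonds join fully substituted carbons and the silyl dienol ether is hydrolytically labile.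

Step 8
Reactants: 19 [4-(benzyloxy)phenyl]{3,5-bis[4-(benzyloxy)benzyl]-6-{2-[3-(benzyloxy)phenyl]ethyl}-4-[(tert-butyldimethylsilyl)oxy]-2-methoxyphenyl}methanone
Product: 20 rac-[4-(benzyloxy)phenyl]{3,5-bis[4-(benzyloxy)benzyl]-6-{2-[3-(benzyloxy)phenyl]ethyl}-4-[(tert-butyldimethylsilyl)oxy]-2-methoxyphenyl}methanol
Conditions: LiAlH4, THF, 0 °C → rt; aq NaOH work-up
Reagents that add atoms: none
Why: Hydride reduction of the diaryl ketone: the small hydride should reach the di-ortho-substituted carbonyl while the shielded aryl silyl ether and the benzyl ethers stay intact; the new carbinol centre is racemic and is removed in step 9.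

Step 9
Reactants: 20 rac-[4-(benzyloxy)phenyl]{3,5-bis[4-(benzyloxy)benzyl]-6-{2-[3-(benzyloxy)phenyl]ethyl}-4-[(tert-butyldimethylsilyl)oxy]-2-methoxyphenyl}methanol
Product: 21 tert-butyl{2,4,6-tris[4-(benzyloxy)benzyl]-3-{2-[3-(benzyloxy)phenyl]ethyl}-5-methoxyphenoxy}dimethylsilane
Conditions: Et3SiH (10 equiv), TFA (3 equiv), CH2Cl2, −40 → 0 °C, 20 added slowly to the premixed reagents
Reagents that add atoms: none
Why: Ionic hydrogenation: acid ionises the doubly benzylic alcohol to a cation stabilised by the 4-benzyloxyphenyl ring and the electron-rich central ring, and the silane, kept in large excess by inverse addition in the cold, should transfer hydride before the cation reacts otherwise; aryl silyl and benzyl ethers tolerate brief cold TFA.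

Step 10
Reactants: 21 tert-butyl{2,4,6-tris[4-(benzyloxy)benzyl]-3-{2-[3-(benzyloxy)phenyl]ethyl}-5-methoxyphenoxy}dimethylsilane
Product: 22 2,4,6-tris[4-(benzyloxy)benzyl]-3-{2-[3-(benzyloxy)phenyl]ethyl}-5-methoxyphenol
Conditions: TBAF, THF, 0 °C → rt; aq NH4Cl
Reagents that add atoms: none
Why: Fluoride-induced cleavage of the aryl silyl ether, driven by Si–F bond formation, frees the C3 phenol; benzyl and methyl ethers are stable to fluoride.

Step 11
Reactants: 22 2,4,6-tris[4-(benzyloxy)benzyl]-3-{2-[3-(benzyloxy)phenyl]ethyl}-5-methoxyphenol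
Product: 23 2,4,6-tris(4-hydroxybenzyl)-3-[2-(3-hydroxyphenyl)ethyl]-5-methoxyphenol (target)
Conditions: H2 (1 atm), 10% Pd/C, EtOAc–MeOH, rt
Reagents that add atoms: none
Why: Catalytic hydrogenolysis of the four benzyl aryl ethers over palladium should give the pentaphenol; the methyl ether and the diarylmethane and bibenzyl C–C bonds are not cleaved at 1 atm.

**Compound list**

1 | cyclohexane-1,3-dione | O=C1CCCC(=O)C1 | starting material
2 | 4-(benzyloxy)benzaldehyde | O=Cc1ccc(OCc2ccccc2)cc1 | starting material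
3 | 2-[4-(benzyloxy)benzylidene]cyclohexane-1,3-dione | O=C1CCCC(=O)C1=Cc1ccc(OCc2ccccc2)cc1 | intermediate (not isolated)
4 | 2-[4-(benzyloxy)benzyl]cyclohexane-1,3-dione | O=C1CCCC(=O)C1Cc1ccc(OCc2ccccc2)cc1 | intermediate
5 | 2-[4-(benzyloxy)benzyl]-3-methoxycyclohex-2-en-1-one | COC1=C(Cc2ccc(OCc3ccccc3)cc2)C(=O)CCC1 | intermediate
6 | 1-(benzyloxy)-4-(bromomethyl)benzene | BrCc1ccc(OCc2ccccc2)cc1 | starting material
7 | lithium 6-[4-(benzyloxy)benzyl]-5-methoxycyclohexa-1,5-dien-1-olate | [Li]OC1=CCCC(OC)=C1Cc1ccc(OCc2ccccc2)cc1 | intermediate (not isolated)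
8 | rac-2,6-bis[4-(benzyloxy)benzyl]-3-methoxycyclohex-2-en-1-one (racemic at C6) | COC1=C(Cc2ccc(OCc3ccccc3)cc2)C(=O)C(Cc2ccc(OCc3ccccc3)cc2)CC1 | intermediate
9 | lithium 2,6-bis[4-(benzyloxy)benzyl]-5-methoxycyclohexa-1,5-dien-1-olate | [Li]OC1=C(Cc2ccc(OCc3ccccc3)cc2)CCC(OC)=C1Cc1ccc(OCc2ccccc2)cc1 | intermediate (not isolated)
10 | 1,3-bis[4-(benzyloxy)benzyl]-2-[(tert-butyldimethylsilyl)oxy]-4-methoxycyclohexa-1,3-diene | COC1=C(Cc2ccc(OCc3ccccc3)cc2)C(O[Si](C)(C)C(C)(C)C)=C(Cc2ccc(OCc3ccccc3)cc2)CC1 | intermediate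
11 | 1-(benzyloxy)-3-(bromomethyl)benzene | BrCc1cccc(OCc2ccccc2)c1 | starting material
12 | trimethyl(prop-1-yn-1-yl)silane | CC#C[Si](C)(C)C | starting material
13 | 3-lithio-1-(trimethylsilyl)propyne | [Li]CC#C[Si](C)(C)C | intermediate (not isolated)
14 | {4-[3-(benzyloxy)phenyl]but-1-yn-1-yl}trimethylsilane | C[Si](C)(C)C#CCCc1cccc(OCc2ccccc2)c1 | intermediate (not isolated)
15 | 1-(benzyloxy)-3-(but-3-yn-1-yl)benzene | C#CCCc1cccc(OCc2ccccc2)c1 | intermediate
16 | 4-(benzyloxy)benzoyl chloride | O=C(Cl)c1ccc(OCc2ccccc2)cc1 | starting material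
17 | 1-[4-(benzyloxy)phenyl]-5-[3-(benzyloxy)phenyl]pent-2-yn-1-one | O=C(C#CCCc1cccc(OCc2ccccc2)c1)c1ccc(OCc2ccccc2)cc1 | intermediate
18 | rac-[4-(benzyloxy)phenyl]{4,6-bis[4-(benzyloxy)benzyl]-3-{2-[3-(benzyloxy)phenyl]ethyl}-5-[(tert-butyldimethylsilyl)oxy]-1-methoxybicyclo[2.2.2]octa-2,5-dien-2-yl}methanone (racemic; bridgehead configurations linked by the bicycle) | COC12CCC(Cc3ccc(OCc4ccccc4)cc3)(C(O[Si](C)(C)C(C)(C)C)=C1Cc1ccc(OCc3ccccc3)cc1)C(CCc1cccc(OCc3ccccc3)c1)=C2C(=O)c1ccc(OCc2ccccc2)cc1 | intermediate (not isolated)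
19 | [4-(benzyloxy)phenyl]{3,5-bis[4-(benzyloxy)benzyl]-6-{2-[3-(benzyloxy)phenyl]ethyl}-4-[(tert-butyldimethylsilyl)oxy]-2-methoxyphenyl}methanone | COc1c(Cc2ccc(OCc3ccccc3)cc2)c(O[Si](C)(C)C(C)(C)C)c(Cc2ccc(OCc3ccccc3)cc2)c(CCc2cccc(OCc3ccccc3)c2)c1C(=O)c1ccc(OCc2ccccc2)cc1 | intermediate
20 | rac-[4-(benzyloxy)phenyl]{3,5-bis[4-(benzyloxy)benzyl]-6-{2-[3-(benzyloxy)phenyl]ethyl}-4-[(tert-butyldimethylsilyl)oxy]-2-methoxyphenyl}methanol (racemic) | COc1c(Cc2ccc(OCc3ccccc3)cc2)c(O[Si](C)(C)C(C)(C)C)c(Cc2ccc(OCc3ccccc3)cc2)c(CCc2cccc(OCc3ccccc3)c2)c1C(O)c1ccc(OCc2ccccc2)cc1 | intermediate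
21 | tert-butyl{2,4,6-tris[4-(benzyloxy)benzyl]-3-{2-[3-(benzyloxy)phenyl]ethyl}-5-methoxyphenoxy}dimethylsilane | COc1c(Cc2ccc(OCc3ccccc3)cc2)c(O[Si](C)(C)C(C)(C)C)c(Cc2ccc(OCc3ccccc3)cc2)c(CCc2cccc(OCc3ccccc3)c2)c1Cc1ccc(OCc2ccccc2)cc1 | intermediate
22 | 2,4,6-tris[4-(benzyloxy)benzyl]-3-{2-[3-(benzyloxy)phenyl]ethyl}-5-methoxyphenol | COc1c(Cc2ccc(OCc3ccccc3)cc2)c(O)c(Cc2ccc(OCc3ccccc3)cc2)c(CCc2cccc(OCc3ccccc3)c2)c1Cc1ccc(OCc2ccccc2)cc1 | intermediate
23 | 2,4,6-tris(4-hydroxybenzyl)-3-[2-(3-hydroxyphenyl)ethyl]-5-methoxyphenol (achiral) | COc1c(Cc2ccc(O)cc2)c(O)c(Cc2ccc(O)cc2)c(CCc2cccc(O)c2)c1Cc1ccc(O)cc1 | target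

**Count and risks**

Total steps: 11. Longest linear sequence: 9 (steps 1–4, then 7–11); the ynone branch adds steps 5 and 6.

Steps most likely to fail:

1. Step 7. Both new bonds join fully substituted carbons, so the cycloaddition may be slower than thermal decay of the partners: protodesilylation or 1,5-hydrogen shift of the diene, and oligomerisation of the ynone. Erosion of regiochemistry is a secondary concern. Fallback, setting out from 15 and 10 and returning at 20: the bulky aroyl activator is replaced by a formyl group. Alkyne 15 is lithiated (n-BuLi, THF, −78 °C) and formylated with DMF (inverse quench into aq KH2PO4) to give 5-[3-(benzyloxy)phenyl]pent-2-ynal F1. The smaller and more electrophilic F1 is heated with diene 10, forming the same two ring bonds through the bicyclic carbaldehyde cycloadduct F2, which loses ethylene to give the hexasubstituted benzaldehyde F3. Addition of commercial 4-(benzyloxy)phenylmagnesium bromide (THF, 0 °C) to F3 then gives carbinol 20, so steps 6–8 are bypassed.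

2. Step 4. Enolisation may occur at the γ-CH2 in place of the tertiary α′-C–H, silylation may occur on carbon, or the silyl group may be lost hydrolytically on isolation. Fallback, setting out from 5 (with aldehyde 2) and returning at 10: the diene is made by regiospecific conjugate hydrosilylation in place of enolate trapping. The kinetic enolate of 5 (LDA, THF, −78 °C) is added to 2 to give the aldol adduct 2-[4-(benzyloxy)benzyl]-6-{[4-(benzyloxy)phenyl](hydroxy)methyl}-3-methoxycyclohex-2-en-1-one F4. This is converted (MsCl, Et3N) into its methanesulfonate F5, and elimination with DBU gives (6E)-2-[4-(benzyloxy)benzyl]-6-[4-(benzyloxy)benzylidene]-3-methoxycyclohex-2-en-1-one F6. Platinum- or rhodium-catalysed 1,4-hydrosilylation of the s-cis exocyclic enone of F6 with tert-butyldimethylsilane (Karstedt's catalyst or RhCl(PPh3)3, toluene, 60 °C) places hydrogen on the benzylidene carbon and silicon on oxygen, giving 10 directly; steps 3 and 4 are bypassed.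

3. Step 9. The diarylmethyl cation may be captured intramolecularly by the activated ring of the neighbouring arylethyl arm (seven-membered Friedel–Crafts closure para to its benzyloxy group), or acid may strip benzyl ethers, in competition with hydride transfer. Fallback, setting out from 20 and returning at 23: the free cation is avoided by removing the benzylic oxygen on a metal surface. Carbinol 20 is acetylated (Ac2O, DMAP, Et3N, CH2Cl2) to give the diarylmethyl acetate F7. Hydrogenation over Pd/C (H2, EtOAc–EtOH, rt) should cleave the benzylic C–OAc bond together with the four benzyl ethers to give the silyl ether of the target, F8, and TBAF in THF then gives 23; steps 9–11 are replaced.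

**Further compounds**

F1 | step 7 | 5-[3-(benzyloxy)phenyl]pent-2-ynal | O=CC#CCCc1cccc(OCc2ccccc2)c1
F2 | step 7 | rac-4,6-bis[4-(benzyloxy)benzyl]-3-{2-[3-(benzyloxy)phenyl]ethyl}-5-[(tert-butyldimethylsilyl)oxy]-1-methoxybicyclo[2.2.2]octa-2,5-diene-2-carbaldehyde | COC12CCC(Cc3ccc(OCc4ccccc4)cc3)(C(O[Si](C)(C)C(C)(C)C)=C1Cc1ccc(OCc3ccccc3)cc1)C(CCc1cccc(OCc3ccccc3)c1)=C2C=O
F3 | step 7 | 3,5-bis[4-(benzyloxy)benzyl]-6-{2-[3-(benzyloxy)phenyl]ethyl}-4-[(tert-butyldimethylsilyl)oxy]-2-methoxybenzaldehyde | COc1c(Cc2ccc(OCc3ccccc3)cc2)c(O[Si](C)(C)C(C)(C)C)c(Cc2ccc(OCc3ccccc3)cc2)c(CCc2cccc(OCc3ccccc3)c2)c1C=O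
F4 | step 4 | 2-[4-(benzyloxy)benzyl]-6-{[4-(benzyloxy)phenyl](hydroxy)methyl}-3-methoxycyclohex-2-en-1-one (racemic, mixture of diastereomers) | COC1=C(Cc2ccc(OCc3ccccc3)cc2)C(=O)C(C(O)c2ccc(OCc3ccccc3)cc2)CC1
F5 | step 4 | [4-(benzyloxy)phenyl]{3-[4-(benzyloxy)benzyl]-4-methoxy-2-oxocyclohex-3-en-1-yl}methyl methanesulfonate (racemic, mixture of diastereomers) | COC1=C(Cc2ccc(OCc3ccccc3)cc2)C(=O)C(C(OS(C)(=O)=O)c2ccc(OCc3ccccc3)cc2)CC1
F6 | step 4 | (6E)-2-[4-(benzyloxy)benzyl]-6-[4-(benzyloxy)benzylidene]-3-methoxycyclohex-2-en-1-one | COC1=C(Cc2ccc(OCc3ccccc3)cc2)C(=O)/C(=C/c2ccc(OCc3ccccc3)cc2)CC1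
F7 | step 9 | rac-[4-(benzyloxy)phenyl]{3,5-bis[4-(benzyloxy)benzyl]-6-{2-[3-(benzyloxy)phenyl]ethyl}-4-[(tert-butyldimethylsilyl)oxy]-2-methoxyphenyl}methyl acetate | COc1c(Cc2ccc(OCc3ccccc3)cc2)c(O[Si](C)(C)C(C)(C)C)c(Cc2ccc(OCc3ccccc3)cc2)c(CCc2cccc(OCc3ccccc3)c2)c1C(OC(C)=O)c1ccc(OCc2ccccc2)cc1
F8 | step 9 | tert-butyl{2,4,6-tris(4-hydroxybenzyl)-3-[2-(3-hydroxyphenyl)ethyl]-5-methoxyphenoxy}dimethylsilane | COc1c(Cc2ccc(O)cc2)c(O[Si](C)(C)C(C)(C)C)c(Cc2ccc(O)cc2)c(CCc2cccc(O)c2)c1Cc1ccc(O)cc1
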